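**Strategy**

The two flavan units are the same monomer used twice, so the route rests on one annulation that builds pyran ring C onto ring A by making O1–C8a and C4a–C4 together. A 2-fluoroaryllithium (lithium on the future C4a, fluorine on the future C8a) attacks a cis-1,3-dioxan-4-one that already contains O1, C2, C3 and C4; ring opening releases acetone, and the freed C2 alkoxide displaces the fluoride, which the new C4 ketone has just activated. The step exploits the ortho relationship of O1 and C4 on ring A. Both C4 centres are set afterwards by trans-selective capture of C4 benzylic cations, first by C6 of a second unit and then by water.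

Key step: step 7

Remark: flavan numbering is used throughout (ring A = benzo ring C4a–C8a, ring B = 2-aryl group, ring C = pyran ring O1–C4). Compounds 1, 2, 4 and 8 are taken as commercial. The CIP descriptor of the upper C4 is R in the benzyl ethers 17 and 18 and S in 19 with no change of geometry, because debenzylation changes the ligand ranking.

**Route**

Step 1
Reactants: 1 (S)-4-benzyloxazolidin-2-one; 2 (benzyloxy)acetyl chloride
Product: 3 (S)-4-benzyl-3-[(benzyloxy)acetyl]oxazolidin-2-one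
Conditions: n-BuLi, THF, −78 °C; then 2, −78 → 0 °C
Reagents that add atoms: none
Why: N-acylation of the lithiated oxazolidinone with an acid chloride is the standard way to load the auxiliary, and no stereocenter is formed.

Step 2
Reactants: 3 (S)-4-benzyl-3-[(benzyloxy)acetyl]oxazolidin-2-one; 4 3,4-bis(benzyloxy)benzaldehyde
Product: 5 (S)-4-benzyl-3-[(2S,3R)-2-(benzyloxy)-3-[3,4-bis(benzyloxy)phenyl]-3-hydroxypropanoyl]oxazolidin-2-one
Conditions: Bu2BOTf, Et3N, CH2Cl2, −78 → 0 °C; then 4, −78 → 0 °C; MeOH, pH 7 buffer, H2O2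
Reagents that add atoms: none
Why: Evans syn aldol reaction of a glycolyl imide: the Z boron enolate reacts through a closed chair transition state on the face remote from the auxiliary benzyl group, which should set the syn pair (2S = future C3, 3R = future C2) that maps onto a 2,3-cis flavan.

Step 3
Reactants: 5 aldol adduct
Product: 6 (2S,3R)-2-(benzyloxy)-3-[3,4-bis(benzyloxy)phenyl]-3-hydroxypropanoic acid
Conditions: LiOH, H2O2, THF/H2O, 0 °C; then Na2SO3; then cold dilute HCl to pH 3
Reagents that add atoms: hydrogen peroxide OO (as lithium hydroperoxide; supplies the carboxyl oxygen)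
Why: Hydroperoxide attacks the exocyclic imide carbonyl selectively (standard auxiliary cleavage), and the cold, short conditions should avoid retro-aldol cleavage and epimerization of the β-hydroxy acid.

Step 4
Reactants: 6 β-hydroxy acid
Product: 7 (5S,6R)-5-(benzyloxy)-6-[3,4-bis(benzyloxy)phenyl]-2,2-dimethyl-1,3-dioxan-4-one
Conditions: 2-methoxypropene, PPTS (cat.), CH2Cl2, 0 °C → rt
Reagents that add atoms: 2-methoxypropene COC(C)=C
Why: Acid-catalysed ketalization of a β-hydroxy acid with an enol ether closes the six-membered dioxanone, which masks O1 and turns C4 into a lactone-type acyl donor; both stereocenters are untouched and end up cis on the ring.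

Step 5
Reactants: 8 3-fluorobenzene-1,2-diol
Product: 9 1,2-bis(benzyloxy)-3-fluorobenzene
Conditions: BnBr, K2CO3, DMF, rt → 60 °C
Reagents that add atoms: benzyl bromide BrCc1ccccc1
Why: Williamson ether synthesis on both phenols under carbonate conditions that leave the aryl fluoride untouched.

Step 6
Reactants: 9 1,2-bis(benzyloxy)-3-fluorobenzene
Product: 10 1,2-bis(benzyloxy)-4-bromo-3-fluorobenzene
Conditions: NBS, MeCN, 0 °C → rt
Reagents that add atoms: N-bromosuccinimide O=C1CCC(=O)N1Br
Why: Electrophilic aromatic bromination should go para to the 1-benzyloxy group, because the 2-benzyloxy group is flanked on both sides and twisted out of conjugation; this puts bromine next to fluorine.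

Step 7
Reactants: 10 1,2-bis(benzyloxy)-4-bromo-3-fluorobenzene; 7 cis-dioxanone
Product: 14 (2R,3S)-3,7,8-tris(benzyloxy)-2-[3,4-bis(benzyloxy)phenyl]chroman-4-one, via aryllithium 11 (not isolated), via lithium lactolate 12 (not isolated), via lithium keto alkoxide 13 (not isolated)
Conditions: n-BuLi (1.0 equiv), THF, −78 °C; then 7, −78 °C; then warm to 0 °C; pH 7 buffer
Reagents that add atoms: none
Why: Bromine–lithium exchange places lithium on the carbon that becomes C4a, next to the fluorine-bearing carbon that becomes C8a, and aryllithium 11 adds once to the lactone carbonyl of 7 to give lactolate 12, which should persist at −78 °C so that no aryllithium is left when the ketone appears. On warming, 12 opens, the hemiketal alkoxide loses acetone, and the C2 alkoxide of 13 displaces fluoride from C8a by addition–elimination (SNAr) through a Meisenheimer intermediate delocalized into the new ortho C4 ketone. The closest known reactions are the addition of organolithiums to 1,3-dioxan-4-ones to give β-hydroxy ketones and the alkoxide SNAr cyclization of 2-fluoroaryl ketones to chroman-4-ones. Ring C closes as a six-membered ring by ipso attack of the alkoxide on C8a, with the departing fluoride outside the ring. No stereocenter is created: C2 and C3 are carried over from the cis dioxanone, so the 2,3-cis chromanone is expected, and the regiochemistry on ring A is fixed by the positions of Br and F in 10. The step needs ring closure to outrun retro-aldol cleavage of 13 and enolization at C3, which the low temperature, the lithium counterion and the absence of base once LiF has formed are expected to secure.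

Step 8
Reactants: 14 2,3-cis chromanone
Product: 15 (2R,3R,4R)-3,7,8-tris(benzyloxy)-2-[3,4-bis(benzyloxy)phenyl]chroman-4-ol
Conditions: NaBH4, CeCl3·7H2O, MeOH/THF, −40 °C; then water
Reagents that add atoms: none
Why: Luche reduction is fast and barely basic, so the cis C2/C3 pair should survive; hydride is expected to enter anti to the axial 3-benzyloxy group and give mainly the 3,4-cis alcohol, and either C4 epimer would serve because C4 is ionized in steps 9 and 10.

Step 9
Reactants: 15 flavan-4-ol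
Product: 16 (2R,3S,4S)-3,7,8-tris(benzyloxy)-4-(benzylsulfanyl)-2-[3,4-bis(benzyloxy)phenyl]chromane
Conditions: BnSH (3 equiv), TMSOTf (10 mol%), CH2Cl2, −40 °C; Et3N quench
Reagents that add atoms: phenylmethanethiol SCc1ccccc1
Why: SN1 substitution (the thiolysis reaction of flavan-4-ols): the C4 benzylic cation, stabilized by the para 7-benzyloxy group, should be captured by the thiol anti to the 3-benzyloxy group to give the 3,4-trans sulfide, which is inert to oxophilic Lewis acids and keeps this unit from ionizing in step 10.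

Step 10
Reactants: 15 flavan-4-ol; 16 4-benzylsulfanyl flavan
Product: 17 (2R,3S,4S)-3,7,8-tris(benzyloxy)-4-(benzylsulfanyl)-2-[3,4-bis(benzyloxy)phenyl]-6-[(2R,3R,4R)-3,7,8-tris(benzyloxy)-2-[3,4-bis(benzyloxy)phenyl]chroman-4-yl]chromane
Conditions: 16 (4 equiv, excess recovered), TMSOTf (20 mol%), CH2Cl2, −78 → −40 °C; Et3N quench
Reagents that add atoms: none
Why: Friedel–Crafts alkylation by the C4 benzylic cation of 15: C6 of 16, ortho to the 7-benzyloxy group and para to O1, is the most nucleophilic and least hindered arene position, and attack anti to the 3-benzyloxy group should make the interflavan bond 3,4-trans, while the sulfide of 16 stays dormant and its excess suppresses self-condensation of 15.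

Step 11
Reactants: 17 dimer sulfide
Product: 18 (2R,3R,4S)-3,7,8-tris(benzyloxy)-2-[3,4-bis(benzyloxy)phenyl]-6-[(2R,3R,4R)-3,7,8-tris(benzyloxy)-2-[3,4-bis(benzyloxy)phenyl]chroman-4-yl]chroman-4-ol
Conditions: AgOTf (silver trifluoromethanesulfonate, 2 equiv), NaHCO3, THF/H2O 9:1, 0 °C, dark, dilute
Reagents that add atoms: water O
Why: Thiophilic activation of the sulfide by silver followed by SN1 hydrolysis: water should capture the lower C4 cation anti to the 3-benzyloxy group, which sets the 3,4-trans (4S) carbinol of the lower unit.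

Step 12
Reactants: 18 deca-O-benzyl dimer
Product: 19 (2R,3R,4S)-2-(3,4-dihydroxyphenyl)-6-[(2R,3R,4S)-2-(3,4-dihydroxyphenyl)-3,7,8-trihydroxychroman-4-yl]chromane-3,4,7,8-tetrol
Conditions: H2 (1 atm), Pd(OH)2/C, THF/MeOH, rt, stopped as soon as debenzylation is complete
Reagents that add atoms: none
Why: Catalytic hydrogenolysis should remove the ten benzyl ethers without touching a stereocenter, provided the reaction is stopped before the benzylic C4–O bond of the lower unit is reduced.

**Compound list**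

1 | (S)-4-benzyloxazolidin-2-one | O=C1N[C@@H](Cc2ccccc2)CO1 | starting material
2 | (benzyloxy)acetyl chloride | O=C(Cl)COCc1ccccc1 | starting material
3 | (S)-4-benzyl-3-[(benzyloxy)acetyl]oxazolidin-2-one | O=C1OC[C@H](Cc2ccccc2)N1C(=O)COCc1ccccc1 | intermediate
4 | 3,4-bis(benzyloxy)benzaldehyde | O=Cc1ccc(OCc2ccccc2)c(OCc2ccccc2)c1 | starting material
5 | (S)-4-benzyl-3-[(2S,3R)-2-(benzyloxy)-3-[3,4-bis(benzyloxy)phenyl]-3-hydroxypropanoyl]oxazolidin-2-one | O=C1OC[C@H](Cc2ccccc2)N1C(=O)[C@@H](OCc1ccccc1)[C@H](O)c1ccc(OCc2ccccc2)c(OCc2ccccc2)c1 | intermediate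
6 | (2S,3R)-2-(benzyloxy)-3-[3,4-bis(benzyloxy)phenyl]-3-hydroxypropanoic acid | O=C(O)[C@@H](OCc1ccccc1)[C@H](O)c1ccc(OCc2ccccc2)c(OCc2ccccc2)c1 | intermediate
7 | (5S,6R)-5-(benzyloxy)-6-[3,4-bis(benzyloxy)phenyl]-2,2-dimethyl-1,3-dioxan-4-one | CC1(C)OC(=O)[C@@H](OCc2ccccc2)[C@H](O1)c1ccc(OCc2ccccc2)c(OCc2ccccc2)c1 | intermediate
8 | 3-fluorobenzene-1,2-diol | Oc1cccc(F)c1O | starting material
9 | 1,2-bis(benzyloxy)-3-fluorobenzene | Fc1cccc(OCc2ccccc2)c1OCc1ccccc1 | intermediate
10 | 1,2-bis(benzyloxy)-4-bromo-3-fluorobenzene | Fc1c(Br)ccc(OCc2ccccc2)c1OCc1ccccc1 | intermediate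
11 | [3,4-bis(benzyloxy)-2-fluorophenyl]lithium | [Li]c1ccc(OCc2ccccc2)c(OCc2ccccc2)c1F | intermediate (not isolated)
12 | lithium (5S,6R)-5-(benzyloxy)-4-[3,4-bis(benzyloxy)-2-fluorophenyl]-6-[3,4-bis(benzyloxy)phenyl]-2,2-dimethyl-1,3-dioxan-4-olate (C4 undefined) | [Li+].[O-]C1(c2ccc(OCc3ccccc3)c(OCc3ccccc3)c2F)OC(C)(C)O[C@H](c2ccc(OCc3ccccc3)c(OCc3ccccc3)c2)[C@@H]1OCc1ccccc1 | intermediate (not isolated)
13 | lithium (1R,2S)-2-(benzyloxy)-3-[3,4-bis(benzyloxy)-2-fluorophenyl]-1-[3,4-bis(benzyloxy)phenyl]-3-oxopropan-1-olate | [Li+].[O-][C@H](c1ccc(OCc2ccccc2)c(OCc2ccccc2)c1)[C@H](OCc1ccccc1)C(=O)c1ccc(OCc2ccccc2)c(OCc2ccccc2)c1F | intermediate (not isolated)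
14 | (2R,3S)-3,7,8-tris(benzyloxy)-2-[3,4-bis(benzyloxy)phenyl]chroman-4-one | O=C1c2ccc(OCc3ccccc3)c(OCc3ccccc3)c2O[C@H](c2ccc(OCc3ccccc3)c(OCc3ccccc3)c2)[C@@H]1OCc1ccccc1 | intermediate
15 | (2R,3R,4R)-3,7,8-tris(benzyloxy)-2-[3,4-bis(benzyloxy)phenyl]chroman-4-ol | O[C@@H]1c2ccc(OCc3ccccc3)c(OCc3ccccc3)c2O[C@H](c2ccc(OCc3ccccc3)c(OCc3ccccc3)c2)[C@@H]1OCc1ccccc1 | intermediate
16 | (2R,3S,4S)-3,7,8-tris(benzyloxy)-4-(benzylsulfanyl)-2-[3,4-bis(benzyloxy)phenyl]chromane | c1ccccc1CS[C@H]1c2ccc(OCc3ccccc3)c(OCc3ccccc3)c2O[C@H](c2ccc(OCc3ccccc3)c(OCc3ccccc3)c2)[C@@H]1OCc1ccccc1 | intermediate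
17 | deca-O-benzyl dimer with 4-benzylsulfanyl lower unit (upper unit 2R,3R,4R; lower unit 2R,3S,4S; both units 2,3-cis-3,4-trans) | C(c5ccccc5)Oc1ccc([C@H]2Oc3c(ccc(OCc5ccccc5)c3OCc5ccccc5)[C@H](c3cc4c(c(OCc5ccccc5)c3OCc5ccccc5)O[C@H](c3ccc(OCc5ccccc5)c(OCc5ccccc5)c3)[C@H](OCc5ccccc5)[C@H]4SCc5ccccc5)[C@H]2OCc5ccccc5)cc1OCc5ccccc5 | intermediate
18 | deca-O-benzyl dimer with free 4-hydroxyl in the lower unit (upper unit 2R,3R,4R; lower unit 2R,3R,4S) | C(c5ccccc5)Oc1ccc([C@H]2Oc3c(ccc(OCc5ccccc5)c3OCc5ccccc5)[C@H](c3cc4c(c(OCc5ccccc5)c3OCc5ccccc5)O[C@H](c3ccc(OCc5ccccc5)c(OCc5ccccc5)c3)[C@H](OCc5ccccc5)[C@H]4O)[C@H]2OCc5ccccc5)cc1OCc5ccccc5 | intermediate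
19 | (2R,3R,4S)-2-(3,4-dihydroxyphenyl)-6-[(2R,3R,4S)-2-(3,4-dihydroxyphenyl)-3,7,8-trihydroxychroman-4-yl]chromane-3,4,7,8-tetrol | Oc1ccc([C@H]2Oc3c(ccc(O)c3O)[C@H](c3cc4c(c(O)c3O)O[C@H](c3ccc(O)c(O)c3)[C@H](O)[C@H]4O)[C@H]2O)cc1O | target

**Count**

Total steps: 12. Longest linear sequence: 10 steps (steps 1–4 and 7–12); steps 5 and 6 form the arene branch that joins at step 7.

**Steps most likely to fail, with fallbacks**

Step 7. The cis C2/C3 relationship may be lost by retro-aldol cleavage and re-addition in the lithium keto alkoxide or by enolization at C3, and the aryllithium may deprotonate the dioxanone at C5 instead of adding. The fallback sets out from compound 5 and works at the alcohol oxidation level, where no enolizable ketone ever exists. Transamination of 5 (AlMe3, MeNHOMe·HCl, CH2Cl2) would give the Weinreb amide F1. Silylation (TBSOTf, 2,6-lutidine) would give the silyl ether F2, and reduction (i-Bu2AlH, THF, −78 °C) the aldehyde F3. Addition of aryllithium 11 (from 10 and n-BuLi, −78 °C) would give the benzylic alcohol F4 as a C1 epimer mixture, and TBAF the diol F5. KHMDS in DMF at 60 °C would then close ring C by alkoxide SNAr at the fluorine-bearing carbon. The fallback returns at compound 15, obtained together with its C4 epimer; both are converted in steps 9 and 10.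

Step 10. Chain growth and self-condensation may compete, because the electrophile and the product each carry a free C6 position on a ring A of the same reactivity as that of the nucleophile. The fallback sets out from compound 15 and blocks that position. NBS (CH2Cl2, −20 °C) would brominate C6 to give the 6-bromo flavan-4-ol F6, whose cation can only be captured by 16. Coupling with 16 (TMSOTf cat., CH2Cl2, −78 °C) would give the bromo dimer sulfide F7, and AgOTf/NaHCO3 in aqueous THF the bromo dimer carbinol F8. Hydrogenolysis (H2, Pd(OH)2/C, NaOAc, THF/MeOH) would remove the benzyl ethers and the aryl bromide together. The fallback returns at compound 19.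

Step 12. Over-reduction may occur: the benzylic C4–O bond of the lower unit becomes more labile to hydrogenolysis as the para 7-hydroxyl is unmasked. The fallback sets out from compound 17 and reveals the carbinol only after debenzylation. Oxidation (mCPBA, 2.2 equiv, CH2Cl2, 0 °C) would give the benzyl sulfone F9, which neither poisons the catalyst nor ionizes. Hydrogenolysis (H2, Pd(OH)2/C, THF/MeOH) would give the free-phenolic sulfone F10. In degassed aqueous NaHCO3/MeCN at rt the 7-phenoxide should expel the sulfinate by 1,6-elimination, and the resulting para-quinone methide should add water anti to the 3-hydroxyl. The fallback returns at compound 19.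

**Further compounds**

F1 | step 7 | (2S,3R)-2-(benzyloxy)-3-[3,4-bis(benzyloxy)phenyl]-3-hydroxy-N-methoxy-N-methylpropanamide | CON(C)C(=O)[C@@H](OCc1ccccc1)[C@H](O)c1ccc(OCc2ccccc2)c(OCc2ccccc2)c1
F2 | step 7 | (2S,3R)-2-(benzyloxy)-3-[3,4-bis(benzyloxy)phenyl]-3-[(tert-butyldimethylsilyl)oxy]-N-methoxy-N-methylpropanamide | CON(C)C(=O)[C@@H](OCc1ccccc1)[C@H](O[Si](C)(C)C(C)(C)C)c1ccc(OCc2ccccc2)c(OCc2ccccc2)c1
F3 | step 7 | (2S,3R)-2-(benzyloxy)-3-[3,4-bis(benzyloxy)phenyl]-3-[(tert-butyldimethylsilyl)oxy]propanal | O=C[C@@H](OCc1ccccc1)[C@H](O[Si](C)(C)C(C)(C)C)c1ccc(OCc2ccccc2)c(OCc2ccccc2)c1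
F4 | step 7 | (2R,3R)-2-(benzyloxy)-1-[3,4-bis(benzyloxy)-2-fluorophenyl]-3-[3,4-bis(benzyloxy)phenyl]-3-[(tert-butyldimethylsilyl)oxy]propan-1-ol (C1 epimer mixture) | OC(c1ccc(OCc2ccccc2)c(OCc2ccccc2)c1F)[C@@H](OCc1ccccc1)[C@H](O[Si](C)(C)C(C)(C)C)c1ccc(OCc2ccccc2)c(OCc2ccccc2)c1
F5 | step 7 | (2S,3R)-2-(benzyloxy)-1-[3,4-bis(benzyloxy)-2-fluorophenyl]-3-[3,4-bis(benzyloxy)phenyl]propane-1,3-diol (C1 epimer mixture) | OC(c1ccc(OCc2ccccc2)c(OCc2ccccc2)c1F)[C@@H](OCc1ccccc1)[C@H](O)c1ccc(OCc2ccccc2)c(OCc2ccccc2)c1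
F6 | step 10 | (2R,3R,4R)-3,7,8-tris(benzyloxy)-2-[3,4-bis(benzyloxy)phenyl]-6-bromochroman-4-ol | O[C@@H]1c2cc(Br)c(OCc3ccccc3)c(OCc3ccccc3)c2O[C@H](c2ccc(OCc3ccccc3)c(OCc3ccccc3)c2)[C@@H]1OCc1ccccc1
F7 | step 10 | deca-O-benzyl dimer sulfide with bromine at C6 of the upper unit (both units 2,3-cis-3,4-trans) | C(c5ccccc5)Oc1ccc([C@H]2Oc3c(cc(Br)c(OCc5ccccc5)c3OCc5ccccc5)[C@H](c3cc4c(c(OCc5ccccc5)c3OCc5ccccc5)O[C@H](c3ccc(OCc5ccccc5)c(OCc5ccccc5)c3)[C@H](OCc5ccccc5)[C@H]4SCc5ccccc5)[C@H]2OCc5ccccc5)cc1OCc5ccccc5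
F8 | step 10 | deca-O-benzyl dimer carbinol with bromine at C6 of the upper unit (both units 2,3-cis-3,4-trans) | C(c5ccccc5)Oc1ccc([C@H]2Oc3c(cc(Br)c(OCc5ccccc5)c3OCc5ccccc5)[C@H](c3cc4c(c(OCc5ccccc5)c3OCc5ccccc5)O[C@H](c3ccc(OCc5ccccc5)c(OCc5ccccc5)c3)[C@H](OCc5ccccc5)[C@H]4O)[C@H]2OCc5ccccc5)cc1OCc5ccccc5
F9 | step 12 | deca-O-benzyl dimer with 4-benzylsulfonyl lower unit (both units 2,3-cis-3,4-trans) | C(c5ccccc5)Oc1ccc([C@H]2Oc3c(ccc(OCc5ccccc5)c3OCc5ccccc5)[C@H](c3cc4c(c(OCc5ccccc5)c3OCc5ccccc5)O[C@H](c3ccc(OCc5ccccc5)c(OCc5ccccc5)c3)[C@H](OCc5ccccc5)[C@H]4S(=O)(=O)Cc5ccccc5)[C@H]2OCc5ccccc5)cc1OCc5ccccc5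
F10 | step 12 | free-phenolic dimer with 4-benzylsulfonyl lower unit (both units 2,3-cis-3,4-trans) | Oc1ccc([C@H]2Oc3c(ccc(O)c3O)[C@H](c3cc4c(c(O)c3O)O[C@H](c3ccc(O)c(O)c3)[C@H](O)[C@H]4S(=O)(=O)Cc5ccccc5)[C@H]2O)cc1O
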